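The rate constants were chosen freely; what happens was integrated by code.

Against an even split, where a catalyst with an equilibrium constant of one comes to rest, the free catalyst in this flask leans towards the dormant form by 2.7 to one.

substrate 0.49 M; partner 1.10 equiv; free catalyst 0.065 mol%; second catalyst 5.1 mol%

    substrate + free catalyst ⇌ free catalyst + intermediate (K1 = 0.36, k1 = 1200 M⁻¹ s⁻¹)
    partner + second catalyst + intermediate → second catalyst + product (k2 = 0.71 M⁻² s⁻¹)
    free catalyst ⇌ dormant form (K3 = 2.7, k3 = 0.0095 s⁻¹)

1. the form that holds most of the catalyst when 50% of the substrate are converted (dormant form / free catalyst)
2. its share of the catalyst then

So my scale starts from an even split, and the end share of dormant form is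

end share = 73.0%

The catalyst starts wholly free, and in steps substrate + free catalyst ⇌ free catalyst + intermediate (K1 = 0.36, k1 = 1200 M⁻¹ s⁻¹) and partner + second catalyst + intermediate → second catalyst + product (k2 = 0.71 M⁻² s⁻¹) the catalysts come out as they went in, so its dormant share climbs towards that end on one exponential. Its rate is 0.781 min⁻¹, the dormancy rate, the forward and reverse constants between free catalyst and dormant form added:

dormant share at time t = end share × (1 − exp(−dormancy rate × t))

Now I turn the settings by hand. The loading of free catalyst appears in neither factor; it enters the exchange of substrate and intermediate, whose rate is 86.6 min⁻¹ as charged and still 23.4 min⁻¹ with the free catalyst down at its end remainder, far faster than the 0.574 min⁻¹ at which partner and second catalyst, as charged, use up intermediate. So I hold substrate and intermediate at their equilibrium ratio, a rapid pre-equilibrium, and the pool of both, as a fraction s of the charge, contains 26.5% intermediate.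

For the clock I use the reaction with partner and second catalyst. The pool falls with rate constant 0.138 min⁻¹ times s times (s + excess of partner), and 50% of the substrate gone means s = 0.680, which integrates to

t = 3.03 min

dormant share = 66.1%, so the larger form is dormant form

With twice the loading of second catalyst, my reckoned clock reads half as long and the same curve gives 50.6%.

The forecast gives dormant form at 66%, the catalyst being “about 90% of the way there”.

The flask holds 66.5% of its catalyst as dormant form and 33.5% as free catalyst, and it reaches that conversion at 3.10 min. Later in this flask, at 9.11 min, the dormancy rate has run for 7.11 relaxation times, so my curve gives 72.9%, and the dormant form in the flask stands at 72.9%.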